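Compound numbers are those of the step list (1–36; 36 is the target). Atom labels: ring B carries C8a on b1, C8c on b2, a dihydrofuran oxygen on b3, H on b4, the second dihydrofuran oxygen on b5 and C8b on b6. Ring C carries C8c on c1, oxygen on c3 and c5, and C7a on c6. Ring D is the dihydrofuran O–C7c–C8c–b2–b3 and ring E is the dihydrofuran O–C7b–C8b–b6–b5.

## Analysis of the target

Compound 36 is a heptaphenolic resveratrol trimer in which a pentasubstituted benzene (ring B) is fused to two 2-aryl-2,3-dihydrofurans (rings D and E) and, through C8c and the C8a methylene, to a seven-membered carbocycle (C7a, C8a, b1, b2, C8c, c1, c6) whose far side is the resorcinol ring C. There are five stereocentres: C7a (S), C8c (S) and C7c (S) around the seven-membered ring and ring D, and C8b (R) and C7b (R) in ring E. Both dihydrofurans are trans, the hydrogen on C8c is trans to the hydrogen on C7a across the seven-membered ring, and ring E is too remote from the other three centres to be set by them. The sensitive groups are the seven free phenols and the two O-benzylic carbons C7b and C7c, whose C–O bonds ionise under acid; the same lability is the lever for turning a cis ring into the trans ring. The synthesis is hard because the seven-membered ring sits between two crowded arenes, C8c is a methine common to the seven-membered ring and ring D, the positions b2, b4 and b6 must be told apart, and a remote pair of centres needs absolute control. The strategy rests on ring C, which has oxygen on c3 and c5, hydrogen on c2 and c4, and neighbouring carbons c1 and c6 bonded to C8c and C7a: carbons c1–c4 are the skeleton of a 6-acyl-4-methoxy-2-pyrone, and c5–c6 are an alkyne that carries boron (the future c5 oxygen) and hangs on C7a. Until C8c is attached, ring B is locally symmetric (b2/b6 and b3/b5 equivalent), so the handles for both dihydrofurans can be installed once, at the start.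

## Retrosynthetic reasoning

**36 to 35.** The seven O–H bonds are traced back to seven O–CH3 bonds. Methyl ethers are chosen because they must pass organolithium reagents, a 180 °C cycloaddition, peroxide and two carbene reactions. The forward step has to cleave all seven without opening the dihydrofurans irreversibly.

**35 to 34.** No skeletal bond is cut; C7b and C7c are inverted. Their O-benzylic C–O bonds ionise reversibly under acid, so the trans rings of 35 are the thermodynamic outcome of an equilibration of the cis,cis compound 34. The ring-forming steps then only have to control C8b and C8c.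

**34 to 28 and 29.** The C8b–C7b bond is cut to diazo compound 33 (from hydrazone 32), whose carbene inserts into a C–H bond of the b5 4-methoxybenzyl ether. The b6–C8b bond is then cut to aryllithium 30 (from bromide 28) and nitrile 29. Ring E is remote, so a chiral catalyst must set C8b, and the insertion does this. The nitrile is used because ketimine 31 exchanges with a nitrogen nucleophile more readily than a carbonyl group flanked by two ortho substituents would condense.

**28 to 25.** The C8c–C7c bond is cut to diazo compound 27, made from hydrazone 26 and ketone 25. The ketone carbon of the dibenzosuberone is C8c, and the b3 ether lies ortho to it. For this reason ring B is carried from the first step as its bis(4-methoxybenzyl) ether: the two benzylic carbons are C7c and C7b of 36. No selective dealkylation next to a ketone and no late benzylation is needed, and Lewis acids are kept away from the finished ring D. The forward step must set C8c relative to C7a.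

**25 to 23.** The c5–O bond is traced to the c5–B bond of 23, through phenol 24. Boron is the only group that the cycloaddition can place at c5 and that is then exchanged for oxygen with retention of position.

**23 to 21 (key disconnection).** Bonds c6–c1 and c5–c4 are cut, and the lactone bridge of 22 is restored in thought. This opens ring C and the seven-membered ring together and leads to acylpyrone 21, in which the alkynylboronate is held on C7a. It is cut here because no other disconnection removes two rings at once while leaving C7a untouched, and because the tether fixes the regiochemistry. The b6 bromide is carried through as a spectator; it marks the site of ring E, which later halogenation could not distinguish from b4 and the activated positions of ring C.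

**21 to 13 and 15.** The C–B bond is cut to terminal alkyne 19, the silyl group is restored (18), the ketone is reduced in thought to carbinol 17, and the b2–C8c bond is cut to aryllithium 16 (from dibromide 13) and aldehyde 15, which comes from pyrone 14. The two bromines of 13 are equivalent, so monolithiation needs no regiocontrol.

**13 to 9 and 12.** The C7a–aryl bond is cut to racemic propargylic carbonate 9 and arylzinc 12 (from 10 through 11). An enantioconvergent coupling sets C7a from a racemate and delivers the alkyne in the same step.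

**9 to 1, 2 and 6.** The carbonate comes from alcohol 8, whose C8a–C7a bond is cut to the benzylic zinc reagent 7 (from chloride 5) and ynal 6. Chloride 5 comes from alcohol 4 by chlorination, 4 from 3 by double ring bromination, and 3 from 1 and two equivalents of 2 by etherification.

## Alternatives that were turned down

**Alternative 1:** Ring D is taken from the chiral pool. The disconnection cuts the b2–C8c bond and traces the dihydrofuran back to the chromanone ring of (S)-naringenin A1, used as its 7,4'-di-O-methyl 5-O-triflyl derivative A2. In the forward key step PhI(OAc)2 and H2SO4 in trimethyl orthoformate enolise A2 and place trivalent iodine on C3; the ring-B carbon then shifts from the carbonyl carbon to C3, and the six-membered ring contracts to the trans dihydrobenzofuran ester A3. In its favour, C7c is bought with its absolute configuration, the trans ring forms directly, and no carbene and no facial-selectivity question arises for ring D. On these points it is stronger than the chosen route. Against it for this target: a flavanone such as A2 racemises by reversible opening of its pyranone ring under the basic conditions needed to tell the three phenols of A1 apart. In A3, C8c is enolisable and carries an ester carbon where 36 has ring C, so ring C must be built from a carboxylate or the ester replaced by an aryl group. The seven-membered ring still has to be closed with C7a controlled from a distance, and b6 carries no handle for ring E. The chosen route pays with a later carbene insertion of uncertain face selectivity, but it gains ring C and the seven-membered ring in one step with C7a already fixed.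

**Alternative 2:** The seven-membered ring and ring D are formed together. The disconnection cuts b2–C8c and O–C7c and leads to stilbene A4 (C8c=C7c), which is tethered through C7a and C8a to a free resorcinol ring B. In the forward step Ru(bpz)3(PF6)2 under visible light with (NH4)2S2O8 removes one electron from the stilbene of A4, b2 attacks C8c, a second oxidation makes C7c a 4-methoxybenzylic cation centre, and the neighbouring phenol oxygen closes onto it to give A5. In its favour, two rings, two bonds and two stereocentres arise in one biomimetic operation, and the trans ring is the direct product. For this part of the molecule it is shorter than the chosen route, which needs a hydrazone, a diazo compound, an insertion and a later epimerisation. Against it: known oxidative phenol–alkene annulations rely on phenols that are themselves oxidised, and a resorcinol closing a seven-membered ring is a different regime. Ring C of A4 is a dimethoxyarene of similar oxidation potential, A5 is more electron-rich than A4, and C8c would be set from C7a under cationic conditions without a controlling element. A5 has a free phenol at b5 but nothing at b6, so ring E would have to be placed by a substitution that cannot separate b6 from b4. The chosen pericyclic step is indifferent to redox-sensitive groups, has its regiochemistry fixed by the tether, and carries a bromide that marks b6.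

**Alternative 3:** Ring C is inserted as an aryne. The disconnection cuts c1–C8c and c6–C7a and leads to the ring-B 2-indanone-1-carboxylate A6 and the 2-silylaryl triflate A7, which is the precursor of the 3,5-dimethoxy aryne. In the forward step CsF strips the silyl group and the triflate from A7, the enolised keto ester A6 adds through C8c to the strained triple bond at c1, the aryl anion at c6 attacks the ketone, and the cyclobutoxide fragments to the seven-membered keto ester A8. In its favour, this two-carbon ring expansion is well established for benzo-fused seven-membered rings, runs under mild conditions, and the alkoxy group next to the strained bond directs the addition correctly. As a ring-forming event it is better precedented and milder than a cycloaddition through a five-atom tether at 180 °C. Against it: A8 fixes no stereocentre. Its ketone sits at C7a, where an aryl group must be added and the tertiary alcohol removed with relative and absolute control. Its ester sits at C8c, where several redox steps are needed before ring D can be closed, and the benzylic ketone enolises towards C8a. A6 and A7 each need several steps, and ring E is again unaddressed. The chosen route sets C7a by catalysis before ring closure and places the ketone at C8c, where ring D needs it.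

Key step: step 13

Assumptions:
- The sense of induction of the pybox ligand (step 7) and of the two antipodal dirhodium catalysts (steps 17 and 19) is taken as drawn; each is checked on the first run and the antipode is used if the opposite sense is found.
- The carbene insertions are taken to give the cis dihydrofurans, as is usual for diaryl carbenes; if a trans ring forms directly, step 20 leaves it unchanged.

## Route

Step 1
Reactants: 1 3,5-dihydroxybenzyl alcohol; 2 4-methoxybenzyl chloride (2.2 equiv)
Product: 3 [3,5-bis(4-methoxybenzyloxy)phenyl]methanol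
Conditions: 2 (2.2 equiv), K2CO3 (3 equiv), 18-crown-6 (cat.), acetone, reflux
Reagents that add atoms: 4-methoxybenzyl chloride (second equivalent), COc1ccc(CCl)cc1
Why: Twofold Williamson etherification: each of the two phenols takes up one molecule of 2, and the benzylic alcohol is not deprotonated by carbonate. The two benzylic carbons installed here become C7c and C7b.

Step 2
Reactants: 3 [3,5-bis(4-methoxybenzyloxy)phenyl]methanol
Product: 4 [2,6-dibromo-3,5-bis(4-methoxybenzyloxy)phenyl]methanol
Conditions: N-bromosuccinimide (2.05 equiv), MeCN, 0 °C, dark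
Reagents that add atoms: N-bromosuccinimide (first equivalent), O=C1CCC(=O)N1Br; N-bromosuccinimide (second equivalent), O=C1CCC(=O)N1Br
Why: Twofold electrophilic aromatic bromination at the two positions ortho to CH2OH, each ortho and para to an alkoxy group and less hindered than C4 between the two ethers. The anisyl rings are far less activated and should react only after both positions are filled.

Step 3
Reactants: 4 [2,6-dibromo-3,5-bis(4-methoxybenzyloxy)phenyl]methanol
Product: 5 2,6-dibromo-3,5-bis(4-methoxybenzyloxy)benzyl chloride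
Conditions: PPh3, N-chlorosuccinimide, THF, 0 °C → rt
Reagents that add atoms: N-chlorosuccinimide, O=C1CCC(=O)N1Cl
Why: Appel-type chlorination through the alkoxyphosphonium salt under neutral conditions that spare the acid-labile benzyl ethers.

Step 4
Reactants: 5 2,6-dibromo-3,5-bis(4-methoxybenzyloxy)benzyl chloride; 6 3-(trimethylsilyl)propynal
Product: 8 rac-1-[2,6-dibromo-3,5-bis(4-methoxybenzyloxy)phenyl]-4-(trimethylsilyl)but-3-yn-2-ol, via benzylic zinc chloride 7 (not isolated)
Conditions: Zn dust, LiCl, THF, 25 °C; then 6, 0 → 25 °C; aq. NH4Cl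
Reagents that add atoms: none
Why: LiCl-promoted zinc insertion into the benzylic C–Cl bond (aryl bromides are inert at 25 °C), then 1,2-addition of the benzylic zinc reagent to the ynal. The alcohol is racemic, which does not matter for the stereoconvergent step 7.

Step 5
Reactants: 8 rac-1-[2,6-dibromo-3,5-bis(4-methoxybenzyloxy)phenyl]-4-(trimethylsilyl)but-3-yn-2-ol
Product: 9 rac-1-[2,6-dibromo-3,5-bis(4-methoxybenzyloxy)phenyl]-4-(trimethylsilyl)but-3-yn-2-yl methyl carbonate
Conditions: ClCO2Me, pyridine, DMAP (cat.), CH2Cl2, 0 °C
Reagents that add atoms: methyl chloroformate, COC(=O)Cl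
Why: O-acylation of the secondary alcohol gives the carbonate, the oxygen leaving group for the nickel-catalysed propargylic substitution.

Step 6
Reactants: 10 4-bromoanisole
Product: 12 4-methoxyphenylzinc iodide (THF solution), via aryl Grignard reagent 11 (not isolated)
Conditions: Mg turnings, THF, 25–50 °C; then ZnI2, THF, 0 °C → rt
Reagents that add atoms: zinc iodide, [Zn+2].[I-].[I-]
Why: Grignard formation followed by transmetalation to zinc gives the mild aryl nucleophile needed for the Negishi coupling.

Step 7
Reactants: 9 rac-1-[2,6-dibromo-3,5-bis(4-methoxybenzyloxy)phenyl]-4-(trimethylsilyl)but-3-yn-2-yl methyl carbonate; 12 4-methoxyphenylzinc iodide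
Product: 13 (S)-{4-[2,6-dibromo-3,5-bis(4-methoxybenzyloxy)phenyl]-3-(4-methoxyphenyl)but-1-yn-1-yl}trimethylsilane
Conditions: 12 (1.6 equiv), NiCl2(dme) (10 mol%), indane-fused pybox ligand (13 mol%, antipode selected for the S product), DME/THF, −20 °C
Reagents that add atoms: none
Why: Nickel-catalysed enantioconvergent Negishi arylation of a racemic propargylic carbonate. Both enantiomers pass through one propargylic radical, and the pybox–nickel aryl complex sets C7a (S). The silyl group disfavours allene formation, and the electron-rich, doubly ortho-substituted aryl bromides should resist oxidative addition at −20 °C.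

Step 8
Reactants: 14 4-methoxy-6-methyl-2H-pyran-2-one
Product: 15 4-methoxy-2-oxo-2H-pyran-6-carbaldehyde
Conditions: SeO2, 1,4-dioxane, 160 °C (sealed tube)
Reagents that add atoms: selenium dioxide, O=[Se]=O
Why: Riley oxidation of the vinylogously activated C6 methyl group of the pyrone to the aldehyde.

Step 9
Reactants: 13 (S)-{4-[2,6-dibromo-3,5-bis(4-methoxybenzyloxy)phenyl]-3-(4-methoxyphenyl)but-1-yn-1-yl}trimethylsilane; 15 4-methoxy-2-oxo-2H-pyran-6-carbaldehyde
Product: 17 6-[{3-bromo-4,6-bis(4-methoxybenzyloxy)-2-[(2S)-2-(4-methoxyphenyl)-4-(trimethylsilyl)but-3-yn-1-yl]phenyl}(hydroxy)methyl]-4-methoxy-2H-pyran-2-one (both carbinol epimers), via aryllithium 16 (not isolated)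
Conditions: n-BuLi (1.05 equiv), THF/Et2O, −100 °C, 5 min; then 15, −100 → −60 °C; aq. NH4Cl
Reagents that add atoms: none
Why: Bromine–lithium exchange at one of the two equivalent bromines, then addition of the aryllithium to the aldehyde, the most electrophilic site of 15. The low temperature and immediate quench are meant to stop the aryllithium from adding across its own silylalkyne (5-exo-dig) or attacking the lactone.

Step 10
Reactants: 17 6-[{3-bromo-4,6-bis(4-methoxybenzyloxy)-2-[(2S)-2-(4-methoxyphenyl)-4-(trimethylsilyl)but-3-yn-1-yl]phenyl}(hydroxy)methyl]-4-methoxy-2H-pyran-2-one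
Product: 18 6-{3-bromo-4,6-bis(4-methoxybenzyloxy)-2-[(2S)-2-(4-methoxyphenyl)-4-(trimethylsilyl)but-3-yn-1-yl]benzoyl}-4-methoxy-2H-pyran-2-one
Conditions: Dess–Martin periodinane, NaHCO3, CH2Cl2, 0 °C → rt
Reagents that add atoms: none
Why: Dess–Martin oxidation of the doubly activated carbinol removes the unwanted stereocentre and gives the non-enolisable aryl pyronyl ketone that makes the pyrone electron-poor.

Step 11
Reactants: 18 6-{3-bromo-4,6-bis(4-methoxybenzyloxy)-2-[(2S)-2-(4-methoxyphenyl)-4-(trimethylsilyl)but-3-yn-1-yl]benzoyl}-4-methoxy-2H-pyran-2-one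
Product: 19 6-{3-bromo-4,6-bis(4-methoxybenzyloxy)-2-[(2R)-2-(4-methoxyphenyl)but-3-yn-1-yl]benzoyl}-4-methoxy-2H-pyran-2-one
Conditions: n-Bu4NF, AcOH, THF, 0 °C
Reagents that add atoms: none
Why: Fluoride-induced protodesilylation of the alkynylsilane, buffered so that the acylpyrone and the propargylic C7a–H are not exposed to base. The descriptor changes from S to R only because ethynyl now ranks below the aryl group.

Step 12
Reactants: 19 6-{3-bromo-4,6-bis(4-methoxybenzyloxy)-2-[(2R)-2-(4-methoxyphenyl)but-3-yn-1-yl]benzoyl}-4-methoxy-2H-pyran-2-one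
Product: 21 6-{3-bromo-4,6-bis(4-methoxybenzyloxy)-2-[(2S)-2-(4-methoxyphenyl)-4-(4,4,5,5-tetramethyl-1,3,2-dioxaborolan-2-yl)but-3-yn-1-yl]benzoyl}-4-methoxy-2H-pyran-2-one, via lithium alkynylborate 20 (not isolated)
Conditions: i-PrOBpin (3 equiv), LiN(SiMe3)2 (1.1 equiv), THF, −78 °C; then HCl in Et2O, −78 °C → rt; filtered, used crude
Reagents that add atoms: 2-isopropoxy-4,4,5,5-tetramethyl-1,3,2-dioxaborolane, CC(C)OB1OC(C)(C)C(C)(C)O1
Why: Acetylide borylation: the amide base removes the alkyne proton in the presence of the borate, the acetylide is captured at once as the ate complex 20, and acid releases isopropanol. The ketone is not enolisable, the amide is non-nucleophilic, and capture by boron should outrun addition to the carbonyl groups.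

Step 13
Reactants: 21 6-{3-bromo-4,6-bis(4-methoxybenzyloxy)-2-[(2S)-2-(4-methoxyphenyl)-4-(4,4,5,5-tetramethyl-1,3,2-dioxaborolan-2-yl)but-3-yn-1-yl]benzoyl}-4-methoxy-2H-pyran-2-one
Product: 23 (10S)-1-bromo-7-methoxy-10-(4-methoxyphenyl)-2,4-bis(4-methoxybenzyloxy)-9-(4,4,5,5-tetramethyl-1,3,2-dioxaborolan-2-yl)-10,11-dihydro-5H-dibenzo[a,d][7]annulen-5-one, via bridged lactone 22 (not isolated)
Conditions: 1,2-dichlorobenzene (0.005 M), BHT, 180 °C (sealed tube, argon)
Reagents that add atoms: none
Why: Thermal [4+2] cycloaddition of the alkyne across C6 and C3 of the 2-pyrone gives the 2-oxabicyclo[2.2.2]octadienone 22, which loses CO2 by retro-[4+2] to the benzene ring; the closest known reactions are the thermal pyrone–alkynylboronate cycloaddition to arylboronates and intramolecular pyrone–alkyne benzannulations. The aroyl group on C6 lowers the LUMO of the diene and the alkynylboronate is an unhindered two-carbon partner. Ring C closes as the six-membered ring of the cycloaddition (bonds c6–c1 and c5–c4), and the seven-membered ring closes as the tether ring of an intramolecular Diels–Alder reaction with the tether on the diene terminus, its five linking atoms (C8c, b2, b1, C8a, C7a) being held by the cis aromatic bond b1–b2 and the sp2 carbonyl. No stereocentre is created, since the bridgeheads of 22 vanish on aromatisation and either face of the pyrone is acceptable. The step needs boron to end on c5 next to c6, and the tether enforces this because the opposite orientation would require the C7a-bound alkyne carbon to reach C3 through a bridged ring. It also needs C7a to survive: the centre has no acidifying carbonyl, the medium is neutral, and once the alkyne is consumed it is a plain diarylmethine. High dilution suppresses intermolecular cycloaddition, and the benzyl ethers and the aryl bromide should be inert at this temperature.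

Step 14
Reactants: 23 (10S)-1-bromo-7-methoxy-10-(4-methoxyphenyl)-2,4-bis(4-methoxybenzyloxy)-9-(4,4,5,5-tetramethyl-1,3,2-dioxaborolan-2-yl)-10,11-dihydro-5H-dibenzo[a,d][7]annulen-5-one
Product: 24 (10S)-1-bromo-9-hydroxy-7-methoxy-10-(4-methoxyphenyl)-2,4-bis(4-methoxybenzyloxy)-10,11-dihydro-5H-dibenzo[a,d][7]annulen-5-one
Conditions: H2O2 (30% aq.), NaOH (aq.), THF, 0 °C
Reagents that add atoms: hydrogen peroxide, OO
Why: Oxidation of the arylboronate by 1,2-migration of the aryl group from boron to oxygen in the hydroperoxide ate complex places the second oxygen of ring C on c5. The non-enolisable diaryl ketone should not undergo Baeyer–Villiger cleavage under these conditions.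

Step 15
Reactants: 24 (10S)-1-bromo-9-hydroxy-7-methoxy-10-(4-methoxyphenyl)-2,4-bis(4-methoxybenzyloxy)-10,11-dihydro-5H-dibenzo[a,d][7]annulen-5-one
Product: 25 (10S)-1-bromo-7,9-dimethoxy-10-(4-methoxyphenyl)-2,4-bis(4-methoxybenzyloxy)-10,11-dihydro-5H-dibenzo[a,d][7]annulen-5-one
Conditions: MeI, K2CO3, DMF, rt
Reagents that add atoms: iodomethane, CI
Why: Williamson methylation of the phenol, so that all future phenols except the two ring-B oxygens are methyl ethers.

Step 16
Reactants: 25 (10S)-1-bromo-7,9-dimethoxy-10-(4-methoxyphenyl)-2,4-bis(4-methoxybenzyloxy)-10,11-dihydro-5H-dibenzo[a,d][7]annulen-5-one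
Product: 26 (10S)-1-bromo-5-hydrazinylidene-7,9-dimethoxy-10-(4-methoxyphenyl)-2,4-bis(4-methoxybenzyloxy)-10,11-dihydro-5H-dibenzo[a,d][7]annulene (E/Z mixture)
Conditions: N2H4·H2O, AcOH (cat.), n-BuOH, 110 °C
Reagents that add atoms: hydrazine (as hydrate), NN
Why: Acid-catalysed condensation of hydrazine with the cyclic diaryl ketone, whose carbonyl is held open by the seven-membered ring.

Step 17
Reactants: 26 (10S)-1-bromo-5-hydrazinylidene-7,9-dimethoxy-10-(4-methoxyphenyl)-2,4-bis(4-methoxybenzyloxy)-10,11-dihydro-5H-dibenzo[a,d][7]annulene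
Product: 28 bromo cis-dihydrofuran with ring D closed (C7a S; C8c S; C7c R; H8c cis to H7c; b5 4-methoxybenzyl ether; b6 bromide), via diazo compound 27 (not isolated)
Conditions: MnO2, CH2Cl2, 0 °C; filtered; then Rh2(S-PTAD)4 (1 mol%), CH2Cl2, −40 °C → rt
Reagents that add atoms: none
Why: MnO2 dehydrogenates the hydrazone to the diaryldiazomethane 27, and the diaryl dirhodium carbene inserts into the neighbouring O–CH2–aryl C–H bond (1,5-insertion) to form C8c–C7c, as known for ortho-benzyloxy diaryl ketone hydrazones. C8c is set by the carbene face that receives hydrogen, controlled by the chiral carboxylate catalyst together with the seven-ring conformation that keeps the C7a aryl group pseudo-equatorial. The C7c aryl group comes out cis to ring C and is corrected in step 20.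

Step 18
Reactants: 28 bromo cis-dihydrofuran with ring D closed (C7a S; C8c S; C7c R); 29 3,5-dimethoxybenzonitrile
Product: 32 hydrazone in which the b6 bromine of 28 is replaced by C(=N–NH2)(3,5-dimethoxyphenyl) (C7a S; C8c S; C7c R), via aryllithium 30 (not isolated), via N-H ketimine 31 (not isolated)
Conditions: n-BuLi, THF, −78 °C; 29, −78 → 0 °C; MeOH; then N2H4·H2O, AcOH, EtOH, 70 °C
Reagents that add atoms: hydrazine (as hydrate), NN
Why: Bromine–lithium exchange at b6, addition of the aryllithium to the nitrile, and exchange of the N–H ketimine with hydrazine. This reaches the hydrazone without condensing hydrazine with a doubly ortho-substituted benzophenone.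

Step 19
Reactants: 32 hydrazone in which the b6 bromine of 28 is replaced by C(=N–NH2)(3,5-dimethoxyphenyl)
Product: 34 cis,cis-bis(dihydrofuran) heptamethyl ether with ring E closed (C7a S; C8c S; C7c R; C8b R; C7b S; H8b cis to H7b), via diazo compound 33 (not isolated)
Conditions: MnO2, CH2Cl2, 0 °C; filtered; then Rh2(R-PTAD)4 (1 mol%), CH2Cl2, −40 °C → rt
Reagents that add atoms: none
Why: Same hydrazone oxidation and carbene C–H insertion as in step 17, now forming C8b–C7b with the b5 ether. Ring E is remote from the other centres, so C8b is set by the catalyst alone; the antipodal catalyst is used because ring E is locally the mirror image of ring D. Insertion into the hydridic α-oxygen benzylic C–H bond should outrun insertion into the hindered tertiary C7a–H bond.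

Step 20
Reactants: 34 cis,cis-bis(dihydrofuran) heptamethyl ether (C7a S; C8c S; C7c R; C8b R; C7b S)
Product: 35 trans,trans-bis(dihydrofuran) heptamethyl ether of 36 (C7a S; C8c S; C7c S; C8b R; C7b R)
Conditions: CF3CO2H, CH2Cl2, 0 °C → rt
Reagents that add atoms: none
Why: Acid ionises each O–C7 bond reversibly to a 4-methoxybenzylic cation that recloses on the neighbouring phenol oxygen, so C7c and C7b equilibrate to the more stable trans rings. C8c and C8b are not part of the ionising bond and keep their configuration.

Step 21
Reactants: 35 trans,trans-bis(dihydrofuran) heptamethyl ether of 36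
Product: 36 CNP0136963.1, the target heptaphenol (C7a S; C8c S; C7c S; C8b R; C7b R)
Conditions: BBr3, CH2Cl2, −78 °C → rt; then MeOH, H2O
Reagents that add atoms: none
Why: Lewis-acid O-demethylation of the seven aryl methyl ethers, the usual last step for oligostilbenoids. Any reversible opening of the dihydrofurans returns to the trans rings already present.

## Compound list

1 | 3,5-dihydroxybenzyl alcohol | OCc1cc(O)cc(O)c1 | starting material
2 | 4-methoxybenzyl chloride | COc1ccc(CCl)cc1 | starting material
3 | [3,5-bis(4-methoxybenzyloxy)phenyl]methanol | OCc1cc(OCc2ccc(OC)cc2)cc(OCc2ccc(OC)cc2)c1 | intermediate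
4 | [2,6-dibromo-3,5-bis(4-methoxybenzyloxy)phenyl]methanol | OCc1c(Br)c(OCc2ccc(OC)cc2)cc(OCc2ccc(OC)cc2)c1Br | intermediate
5 | 2,6-dibromo-3,5-bis(4-methoxybenzyloxy)benzyl chloride | ClCc1c(Br)c(OCc2ccc(OC)cc2)cc(OCc2ccc(OC)cc2)c1Br | intermediate
6 | 3-(trimethylsilyl)propynal | C[Si](C)(C)C#CC=O | starting material
7 | [2,6-dibromo-3,5-bis(4-methoxybenzyloxy)benzyl]zinc chloride (not isolated) | Cl[Zn]Cc1c(Br)c(OCc2ccc(OC)cc2)cc(OCc2ccc(OC)cc2)c1Br | intermediate
8 | rac-1-[2,6-dibromo-3,5-bis(4-methoxybenzyloxy)phenyl]-4-(trimethylsilyl)but-3-yn-2-ol | C[Si](C)(C)C#CC(O)Cc1c(Br)c(OCc2ccc(OC)cc2)cc(OCc2ccc(OC)cc2)c1Br | intermediate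
9 | rac-1-[2,6-dibromo-3,5-bis(4-methoxybenzyloxy)phenyl]-4-(trimethylsilyl)but-3-yn-2-yl methyl carbonate | COC(=O)OC(Cc1c(Br)c(OCc2ccc(OC)cc2)cc(OCc2ccc(OC)cc2)c1Br)C#C[Si](C)(C)C | intermediate
10 | 4-bromoanisole | COc1ccc(Br)cc1 | starting material
11 | 4-methoxyphenylmagnesium bromide (not isolated) | COc1ccc([Mg]Br)cc1 | intermediate
12 | 4-methoxyphenylzinc iodide | COc1ccc([Zn]I)cc1 | intermediate
13 | (S)-{4-[2,6-dibromo-3,5-bis(4-methoxybenzyloxy)phenyl]-3-(4-methoxyphenyl)but-1-yn-1-yl}trimethylsilane | COc1ccc([C@@H](C#C[Si](C)(C)C)Cc2c(Br)c(OCc3ccc(OC)cc3)cc(OCc3ccc(OC)cc3)c2Br)cc1 | intermediate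
14 | 4-methoxy-6-methyl-2H-pyran-2-one | COc1cc(C)oc(=O)c1 | starting material
15 | 4-methoxy-2-oxo-2H-pyran-6-carbaldehyde | COc1cc(C=O)oc(=O)c1 | intermediate
16 | {3-bromo-4,6-bis(4-methoxybenzyloxy)-2-[(2S)-2-(4-methoxyphenyl)-4-(trimethylsilyl)but-3-yn-1-yl]phenyl}lithium (not isolated) | COc1ccc([C@@H](C#C[Si](C)(C)C)Cc2c([Li])c(OCc3ccc(OC)cc3)cc(OCc3ccc(OC)cc3)c2Br)cc1 | intermediate
17 | 6-[{3-bromo-4,6-bis(4-methoxybenzyloxy)-2-[(2S)-2-(4-methoxyphenyl)-4-(trimethylsilyl)but-3-yn-1-yl]phenyl}(hydroxy)methyl]-4-methoxy-2H-pyran-2-one (both carbinol epimers) | COc1ccc([C@@H](C#C[Si](C)(C)C)Cc2c(C(O)c3cc(OC)cc(=O)o3)c(OCc3ccc(OC)cc3)cc(OCc3ccc(OC)cc3)c2Br)cc1 | intermediate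
18 | 6-{3-bromo-4,6-bis(4-methoxybenzyloxy)-2-[(2S)-2-(4-methoxyphenyl)-4-(trimethylsilyl)but-3-yn-1-yl]benzoyl}-4-methoxy-2H-pyran-2-one | COc1ccc([C@@H](C#C[Si](C)(C)C)Cc2c(C(=O)c3cc(OC)cc(=O)o3)c(OCc3ccc(OC)cc3)cc(OCc3ccc(OC)cc3)c2Br)cc1 | intermediate
19 | 6-{3-bromo-4,6-bis(4-methoxybenzyloxy)-2-[(2R)-2-(4-methoxyphenyl)but-3-yn-1-yl]benzoyl}-4-methoxy-2H-pyran-2-one | COc1ccc([C@@H](C#C)Cc2c(C(=O)c3cc(OC)cc(=O)o3)c(OCc3ccc(OC)cc3)cc(OCc3ccc(OC)cc3)c2Br)cc1 | intermediate
20 | lithium isopropoxy(pinacolato)borate of alkyne 19, boron on the terminal alkyne carbon, (S) (not isolated) | [Li+].COc1ccc([C@@H](C#C[B-]2(OC(C)C)OC(C)(C)C(C)(C)O2)Cc2c(C(=O)c3cc(OC)cc(=O)o3)c(OCc3ccc(OC)cc3)cc(OCc3ccc(OC)cc3)c2Br)cc1 | intermediate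
21 | 6-{3-bromo-4,6-bis(4-methoxybenzyloxy)-2-[(2S)-2-(4-methoxyphenyl)-4-(4,4,5,5-tetramethyl-1,3,2-dioxaborolan-2-yl)but-3-yn-1-yl]benzoyl}-4-methoxy-2H-pyran-2-one | COc1ccc([C@@H](C#CB2OC(C)(C)C(C)(C)O2)Cc2c(C(=O)c3cc(OC)cc(=O)o3)c(OCc3ccc(OC)cc3)cc(OCc3ccc(OC)cc3)c2Br)cc1 | intermediate
22 | bridged lactone cycloadduct of 21 (2-oxabicyclo[2.2.2]octa-5,7-dien-3-one; alkyne carbons bonded to pyrone C6 and C3; C7a S, bridgeheads undefined) (not isolated) | COc1ccc([C@@H]2Cc3c(Br)c(OCc4ccc(OC)cc4)cc(OCc4ccc(OC)cc4)c3C(=O)C45OC(=O)C(C(OC)=C4)C(B6OC(C)(C)C(C)(C)O6)=C52)cc1 | intermediate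
23 | (10S)-1-bromo-7-methoxy-10-(4-methoxyphenyl)-2,4-bis(4-methoxybenzyloxy)-9-(4,4,5,5-tetramethyl-1,3,2-dioxaborolan-2-yl)-10,11-dihydro-5H-dibenzo[a,d][7]annulen-5-one | COc1ccc([C@@H]2Cc3c(Br)c(OCc4ccc(OC)cc4)cc(OCc4ccc(OC)cc4)c3C(=O)c3cc(OC)cc(B4OC(C)(C)C(C)(C)O4)c32)cc1 | intermediate
24 | (10S)-1-bromo-9-hydroxy-7-methoxy-10-(4-methoxyphenyl)-2,4-bis(4-methoxybenzyloxy)-10,11-dihydro-5H-dibenzo[a,d][7]annulen-5-one | COc1ccc([C@@H]2Cc3c(Br)c(OCc4ccc(OC)cc4)cc(OCc4ccc(OC)cc4)c3C(=O)c3cc(OC)cc(O)c32)cc1 | intermediate
25 | (10S)-1-bromo-7,9-dimethoxy-10-(4-methoxyphenyl)-2,4-bis(4-methoxybenzyloxy)-10,11-dihydro-5H-dibenzo[a,d][7]annulen-5-one | COc1ccc([C@@H]2Cc3c(Br)c(OCc4ccc(OC)cc4)cc(OCc4ccc(OC)cc4)c3C(=O)c3cc(OC)cc(OC)c32)cc1 | intermediate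
26 | (10S)-1-bromo-5-hydrazinylidene-7,9-dimethoxy-10-(4-methoxyphenyl)-2,4-bis(4-methoxybenzyloxy)-10,11-dihydro-5H-dibenzo[a,d][7]annulene (E/Z mixture) | COc1ccc([C@@H]2Cc3c(Br)c(OCc4ccc(OC)cc4)cc(OCc4ccc(OC)cc4)c3C(=NN)c3cc(OC)cc(OC)c32)cc1 | intermediate
27 | (10S)-1-bromo-5-diazo-7,9-dimethoxy-10-(4-methoxyphenyl)-2,4-bis(4-methoxybenzyloxy)-10,11-dihydro-5H-dibenzo[a,d][7]annulene (not isolated) | COc1ccc([C@@H]2Cc3c(Br)c(OCc4ccc(OC)cc4)cc(OCc4ccc(OC)cc4)c3C(=[N+]=[N-])c3cc(OC)cc(OC)c32)cc1 | intermediate
28 | bromo cis-dihydrofuran with ring D (O–C7c–C8c–b2–b3) closed (C7a S; C8c S; C7c R; H8c cis to H7c; 4-methoxyphenyl on C7c; b5 4-methoxybenzyl ether; b6 bromide) | COc1ccc([C@@H]2Cc3c4c(cc(OCc5ccc(OC)cc5)c3Br)O[C@@H](c3ccc(OC)cc3)[C@H]4c3cc(OC)cc(OC)c32)cc1 | intermediate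
29 | 3,5-dimethoxybenzonitrile | COc1cc(C#N)cc(OC)c1 | starting material
30 | b6-lithio derivative of 28 (not isolated) | COc1ccc([C@@H]2Cc3c4c(cc(OCc5ccc(OC)cc5)c3[Li])O[C@@H](c3ccc(OC)cc3)[C@H]4c3cc(OC)cc(OC)c32)cc1 | intermediate
31 | N-H ketimine: 28 with the b6 bromine replaced by C(=NH)(3,5-dimethoxyphenyl) (not isolated) | COc1ccc([C@@H]2Cc3c4c(cc(OCc5ccc(OC)cc5)c3C(=N)c3cc(OC)cc(OC)c3)O[C@@H](c3ccc(OC)cc3)[C@H]4c3cc(OC)cc(OC)c32)cc1 | intermediate
32 | hydrazone: 28 with the b6 bromine replaced by C(=N–NH2)(3,5-dimethoxyphenyl) (C7a S; C8c S; C7c R) | COc1ccc([C@@H]2Cc3c4c(cc(OCc5ccc(OC)cc5)c3C(=NN)c3cc(OC)cc(OC)c3)O[C@@H](c3ccc(OC)cc3)[C@H]4c3cc(OC)cc(OC)c32)cc1 | intermediate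
33 | diazo compound: 28 with the b6 bromine replaced by C(=N2)(3,5-dimethoxyphenyl) (not isolated) | COc1ccc([C@@H]2Cc3c4c(cc(OCc5ccc(OC)cc5)c3C(=[N+]=[N-])c3cc(OC)cc(OC)c3)O[C@@H](c3ccc(OC)cc3)[C@H]4c3cc(OC)cc(OC)c32)cc1 | intermediate
34 | cis,cis-bis(dihydrofuran) heptamethyl ether with ring E (O–C7b–C8b–b6–b5) closed (C7a S; C8c S; C7c R; C8b R; C7b S) | COc1ccc([C@@H]2Cc3c4c(cc5c3[C@@H](c3cc(OC)cc(OC)c3)[C@@H](c3ccc(OC)cc3)O5)O[C@@H](c3ccc(OC)cc3)[C@H]4c3cc(OC)cc(OC)c32)cc1 | intermediate
35 | trans,trans-bis(dihydrofuran) heptamethyl ether of 36 (C7a S; C8c S; C7c S; C8b R; C7b R) | COc1ccc([C@@H]2Cc3c4c(cc5c3[C@@H](c3cc(OC)cc(OC)c3)[C@H](c3ccc(OC)cc3)O5)O[C@H](c3ccc(OC)cc3)[C@H]4c3cc(OC)cc(OC)c32)cc1 | intermediate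
36 | CNP0136963.1 (C7a S; C8c S; C7c S; C8b R; C7b R) | Oc1ccc([C@@H]2Cc3c4c(cc5c3[C@@H](c3cc(O)cc(O)c3)[C@H](c3ccc(O)cc3)O5)O[C@H](c3ccc(O)cc3)[C@H]4c3cc(O)cc(O)c32)cc1 | target

## Step count and least certain steps

Total: 21 steps. Longest linear sequence: 19 steps (1–5, 7, 9–21); steps 6 and 8 are side branches.

**Step 13 (key step).** The cycloaddition through a five-atom tether may be slower than thermal decay of the substrate: protodeboronation of the alkynylboronate, loss of a 4-methoxybenzyl group, or propargyl–allenyl isomerisation at C7a. Fallback: setting out from alkyne 19, deprotonation with LiN(SiMe3)2 at −78 °C and quenching with chlorodimethylsilane should give the dimethylsilyl alkyne F1. This is a more electron-rich partner for the electron-poor acylpyrone and has no C–B bond to lose. Heating as in step 13 should lead through the bridged lactone F2 to the aryl dimethylsilane F3. Tamao-type oxidation (H2O2, KF, KHCO3, THF/MeOH) converts the C–Si bond to C–OH and returns to the route at phenol 24.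

**Step 7.** The bulky homobenzylic substituent may slow capture of the propargylic radical and erode enantioselectivity, and low-valent nickel may insert into the aryl bromides. Fallback: setting out from chloride 5 (through zinc reagent 7), addition to 4-methoxybenzaldehyde gives the alcohol F4, and PPh3 with N-chlorosuccinimide gives the benzylic chloride F5. A copper-catalysed enantioconvergent radical coupling with ethynyltrimethylsilane (CuI, chiral cinchona-derived N,N,P ligand, Cs2CO3, Et2O) forms the C7a–alkyne bond and returns to the route at 13. Here the aryl group is in place first and the alkyne is the coupling partner.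

**Step 12.** The acetylide or the amide may add to the activated acylpyrone before boron captures the acetylide, and the alkynylboronate may hydrolyse on work-up. Fallback: setting out from carbinol 17, buffered n-Bu4NF gives the terminal alkyne F6. Treatment with LiN(SiMe3)2 (2.2 equiv) and i-PrOBpin, then HCl in Et2O, gives the alkynylboronate carbinol F7; the carbinol is masked as its alkoxide and the pyrone is not yet acyl-activated. Dess–Martin oxidation returns to the route at 21.

**Step 17.** The resident C7a centre and the catalyst may favour opposite faces of the carbene, giving poor facial selectivity at C8c, and the hindered diazo compound may couple to an azine before it reaches rhodium. Fallback: setting out from ketone 25, Norrish–Yang photocyclisation (350 nm, benzene; δ-hydrogen abstraction from the ortho benzyl ether and closure of the 1,5-biradical) should give the tertiary benzylic alcohol F8. Ionic deoxygenation (Et3SiH, CF3CO2H, CH2Cl2, −40 °C) delivers hydride to the planar dibenzylic cation anti to the C7c aryl group and returns to the route at 28. The stereo-determining events are then a biradical closure and an external hydride delivery, not a carbene face; the sense of C7c relative to C7a in the photocyclisation is itself not secured.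

**Step 18.** The aryllithium flanked by two ortho substituents may add slowly to the nitrile, or the crowded ketimine may exchange slowly with hydrazine. Fallback: setting out from bromide 28 (through aryllithium 30), inverse addition to 3,5-dimethoxybenzoyl chloride at −78 °C gives the diaryl ketone F9, which is too hindered for a second addition. Condensation with hydrazine under forcing conditions (N2H4·H2O, ethylene glycol, 130 °C) returns to the route at 32.

## Further compounds

F1 | step 13 | 6-{3-bromo-2-[(2S)-4-(dimethylsilyl)-2-(4-methoxyphenyl)but-3-yn-1-yl]-4,6-bis(4-methoxybenzyloxy)benzoyl}-4-methoxy-2H-pyran-2-one | COc1ccc([C@@H](C#C[SiH](C)C)Cc2c(C(=O)c3cc(OC)cc(=O)o3)c(OCc3ccc(OC)cc3)cc(OCc3ccc(OC)cc3)c2Br)cc1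
F2 | step 13 | bridged lactone cycloadduct of F1 (as 22, dimethylsilyl in place of the boronate) | COc1ccc([C@@H]2Cc3c(Br)c(OCc4ccc(OC)cc4)cc(OCc4ccc(OC)cc4)c3C(=O)C45OC(=O)C(C(OC)=C4)C([SiH](C)C)=C52)cc1
F3 | step 13 | (10S)-1-bromo-9-(dimethylsilyl)-7-methoxy-10-(4-methoxyphenyl)-2,4-bis(4-methoxybenzyloxy)-10,11-dihydro-5H-dibenzo[a,d][7]annulen-5-one | COc1ccc([C@@H]2Cc3c(Br)c(OCc4ccc(OC)cc4)cc(OCc4ccc(OC)cc4)c3C(=O)c3cc(OC)cc([SiH](C)C)c32)cc1
F4 | step 7 | rac-2-[2,6-dibromo-3,5-bis(4-methoxybenzyloxy)phenyl]-1-(4-methoxyphenyl)ethanol | COc1ccc(C(O)Cc2c(Br)c(OCc3ccc(OC)cc3)cc(OCc3ccc(OC)cc3)c2Br)cc1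
F5 | step 7 | rac-1-chloro-2-[2,6-dibromo-3,5-bis(4-methoxybenzyloxy)phenyl]-1-(4-methoxyphenyl)ethane | COc1ccc(C(Cl)Cc2c(Br)c(OCc3ccc(OC)cc3)cc(OCc3ccc(OC)cc3)c2Br)cc1
F6 | step 12 | 6-[{3-bromo-4,6-bis(4-methoxybenzyloxy)-2-[(2R)-2-(4-methoxyphenyl)but-3-yn-1-yl]phenyl}(hydroxy)methyl]-4-methoxy-2H-pyran-2-one (both carbinol epimers) | COc1ccc([C@@H](C#C)Cc2c(C(O)c3cc(OC)cc(=O)o3)c(OCc3ccc(OC)cc3)cc(OCc3ccc(OC)cc3)c2Br)cc1
F7 | step 12 | 6-[{3-bromo-4,6-bis(4-methoxybenzyloxy)-2-[(2S)-2-(4-methoxyphenyl)-4-(4,4,5,5-tetramethyl-1,3,2-dioxaborolan-2-yl)but-3-yn-1-yl]phenyl}(hydroxy)methyl]-4-methoxy-2H-pyran-2-one (both carbinol epimers) | COc1ccc([C@@H](C#CB2OC(C)(C)C(C)(C)O2)Cc2c(C(O)c3cc(OC)cc(=O)o3)c(OCc3ccc(OC)cc3)cc(OCc3ccc(OC)cc3)c2Br)cc1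
F8 | step 17 | C8c tertiary alcohol of 28 (hydroxyl in place of H8c, C8c configuration undefined; C7a S; C7c drawn with the same spatial arrangement as in 28) | COc1ccc([C@@H]2Cc3c4c(cc(OCc5ccc(OC)cc5)c3Br)O[C@@H](c3ccc(OC)cc3)C4(O)c3cc(OC)cc(OC)c32)cc1
F9 | step 18 | diaryl ketone: 28 with the b6 bromine replaced by 3,5-dimethoxybenzoyl (C7a S; C8c S; C7c R) | COc1ccc([C@@H]2Cc3c4c(cc(OCc5ccc(OC)cc5)c3C(=O)c3cc(OC)cc(OC)c3)O[C@@H](c3ccc(OC)cc3)[C@H]4c3cc(OC)cc(OC)c32)cc1
A1 | alternative 1 | (S)-naringenin | O=C1C[C@@H](c2ccc(O)cc2)Oc2cc(O)cc(O)c12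
A2 | alternative 1 | (2S)-7-methoxy-2-(4-methoxyphenyl)-4-oxo-3,4-dihydro-2H-chromen-5-yl trifluoromethanesulfonate | O=C1C[C@@H](c2ccc(OC)cc2)Oc2cc(OC)cc(OS(=O)(=O)C(F)(F)F)c12
A3 | alternative 1 | methyl (2S,3S)-6-methoxy-2-(4-methoxyphenyl)-4-{[(trifluoromethyl)sulfonyl]oxy}-2,3-dihydro-1-benzofuran-3-carboxylate (trans) | COC(=O)[C@H]1c2c(OS(=O)(=O)C(F)(F)F)cc(OC)cc2O[C@@H]1c1ccc(OC)cc1
A4 | alternative 2 | 5-[(2S)-2-{2,4-dimethoxy-6-[(E)-2-(4-methoxyphenyl)ethenyl]phenyl}-2-(4-methoxyphenyl)ethyl]benzene-1,3-diol | COc1ccc(/C=C/c2cc(OC)cc(OC)c2[C@@H](Cc2cc(O)cc(O)c2)c2ccc(OC)cc2)cc1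
A5 | alternative 2 | seven-ring core with trans dihydrofuran ring D, free b5 phenol and unsubstituted b6 (C7a S; C8c S; C7c S) | COc1ccc([C@@H]2Cc3c4c(cc(O)c3)O[C@H](c3ccc(OC)cc3)[C@H]4c3cc(OC)cc(OC)c32)cc1
A6 | alternative 3 | methyl 5,7-bis(benzyloxy)-2-oxo-2,3-dihydro-1H-indene-1-carboxylate | COC(=O)C1C(=O)Cc2cc(OCc3ccccc3)cc(OCc3ccccc3)c12
A7 | alternative 3 | 3,5-dimethoxy-2-(trimethylsilyl)phenyl trifluoromethanesulfonate | COc1cc(OC)c([Si](C)(C)C)c(OS(=O)(=O)C(F)(F)F)c1
A8 | alternative 3 | seven-membered keto ester with the ketone at C7a and the methyl ester on C8c (C8c without defined configuration) | COC(=O)C1c2c(OCc3ccccc3)cc(OCc3ccccc3)cc2CC(=O)c2c(OC)cc(OC)cc12
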